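All runs come from a simulation with constants of no real substance.

**Midnight's plateau.** Midnight, the flask asked about, showed target readings flattening by 8.00 min, and spring, run warmer, stood higher at 20.5%.

in all of them: substrate 0.050 M; catalyst 25 µM
- midnight: temperature 5 °C; the very flask that is asked about, followed so far
- spring: temperature 11 °C; run made earlier
- flask: temperature 5 °C; time 10 min

| run | time / min | target / % |
|---|---|---|
| midnight | 2.00 | 13.1 |
| midnight | 4.00 | 15.5 |
| midnight | 6.00 | 16.0 |
| midnight | 8.00 | 16.1 |
| spring | 2.00 | 15.7 |
| spring | 4.00 | 18.3 |
| spring | 6.00 | 19.9 |
| spring | 8.00 | 20.5 |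

(each reading ± 0.5 percentage points)

- theta: change nothing and wait 20 min more
- eta: at 10 min raise the temperature by 10 K, then wait 20 min
- epsilon: at 10 min take out 90% of the target then present, then wait 20 min
- delta: at 10 min add catalyst, 50.0% of the amount charged, then wait 20 min

* target, in percent of the substrate first charged, at 10 min
* the remedy with the largest gain of target, or "none" below 2 percentage points (theta / eta / epsilon / delta / none)
* target present, with what was taken out counted in, in percent of the substrate first charged, after eta
* target present, with what was taken out counted in, in percent of the substrate first charged, after delta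

- target taken out counts as made
- what was read earlier has a scatter of 0.5 percentage points, one standard deviation
- additions bring no volume worth counting

**One number.** I named the plateau share φ, c(target) over the c(substrate) charged once target stops rising, and read it from midnight's last point as 16.1%. I wagered on thermodynamic control: of the material free to interconvert, target keeps the share φ. The readings did not tell this from a dying catalyst, so this stayed a wager.

**Reading it off.** Taking out 90% of the target shrinks the pool by that much of φ, and target refills to φ of what remains, a gain of 12 percentage points. Scaling the spring ratio over 10 K puts the plateau at 24.1%, a gain of 8 points, which is smaller. On this wager, waiting and fresh catalyst leave φ unmoved, so for midnight I put delta at φ and chose epsilon.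

**Was it enough?** Not quite, since φ says where and not when. Midnight's gap to φ shrank from 3 points to 0.6 points in 2.00 min, giving a closing rate λ of 0.805 min⁻¹. Then λ times 10 min is 8.05, so 1/λ is far shorter than the time asked, and I put midnight at φ.

**The result.** The forecast, holding that “waiting or heating gains almost nothing”, gave 16.2% at the asked time, delta as the remedy, 16.4% after eta and 23.6% after delta. The flask gave 16.7% and epsilon, with a gain of 13 points against my 12 points, then 22.9% after eta and 17.5% after delta.

    target + catalyst ⇌ isomer of the product A + catalyst, rate k1*[catalyst]*[target] forward; the back reaction follows from the equilibrium constant (K = 2.70, k = 370 L mol⁻¹ s⁻¹, Ea = 36.0 kJ mol⁻¹, ΔH = −61.0 kJ mol⁻¹)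
    substrate + catalyst ⇌ target + catalyst, rate k2*[substrate]*[catalyst] forward; the back reaction follows from the equilibrium constant (K = 4.70, k = 120 L mol⁻¹ s⁻¹, Ea = 39.0 kJ mol⁻¹, ΔH = −19.0 kJ mol⁻¹)
    catalyst ⇌ dormant form (K = 0.830, k = 0.00220 s⁻¹, Ea = 88.0 kJ mol⁻¹, ΔH = −27.0 kJ mol⁻¹)
    target + catalyst ⇌ isomer of the product B + catalyst, rate k4*[catalyst]*[target] forward; the back reaction follows from the equilibrium constant (K = 1.80, k = 330 L mol⁻¹ s⁻¹, Ea = 44.0 kJ mol⁻¹, ΔH = 7.00 kJ mol⁻¹)
    isomer of the product A ⇌ substrate (k = 1.30 × 10⁻⁴ s⁻¹, Ea = 94.0 kJ mol⁻¹)
    (constants at 5 °C)

**What stood there.** Target's forward half-life into isomer of the product B, way back not counted and the other concentrations as charged, was 1.4 min, short against 10 min. At 10.0 min the flask made target 1.12 times as fast as it used it up, each step taken net, with target at 16.7%.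

**Second flask.** For the neighbour flask, the same charge read at 4.0 min, φ less its unclosed gap gives 15.5%. The computed target there is 15.2%, with 38.8% substrate remaining.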